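**Assumption:** (R)-4-methyltetrahydropyran-2-one (1), (E)-3-methylpent-2-enoic acid (10), 3-(TBS-oxy)propanal (13) and 3-methylbuta-1,2-diene (14) are purchasable as single enantiomer or isomer, and the final hydroxy-diketone closes to the drawn hemiketal under thermodynamic control.

## Retrosynthetic overview
1. Target 24 comes from the open hydroxy-diketone, which closes spontaneously to the hemiketal. That precursor is made by oxidising the C-a carbinol of the THF-bridged 14-membered macrocycle 21/22.
2. The THF ring and the quaternary C(i)–O centre come from the key step, a radical 5-exo cyclisation (C(h)–C(i) bond) of a primary iodide onto the E-β-alkoxy enone of macrocycle 19. The macrocycle forces the two ring chains on C(f) and C(i) to be cis. The C(j) hydroxyl is added afterwards by enolate hydroxylation.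
3. Macrocycle 19 comes from ring-closing metathesis (E-alkene) of enol ether 18. Enol ether 18 comes from oxa-Michael addition of iodo-alcohol 17 to α-acyloxy ynone 12.
4. Ynone 12 comes from lactone 1, which supplies the C(m) methyl centre. The C(o), C(b) and C(l) centres are set by asymmetric vinylation, Brown crotylation and Davis hydroxylation. Iodo-alcohol 17 comes from a reverse-prenylation of 3-(TBS-oxy)propanal.
5. Ring order: 14-membered macrocycle (RCM), then THF (radical), then THP hemiketal (last, spontaneous).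

## Route

**Step 1**
Reactants: 1 (R)-4-methyltetrahydropyran-2-one
Product: 2 (R)-5-hydroxy-N-methoxy-N,3-dimethylpentanamide
Conditions: MeNH(OMe)·HCl, Me3Al, CH2Cl2, 0 °C → rt
Reagents that add atoms: N,O-dimethylhydroxylamine, CNOC
Why: Me3Al-promoted Weinreb aminolysis opens the lactone at the acyl carbon and leaves the C(m) stereocentre untouched.

**Step 2**
Reactants: 2
Product: 3 (R)-N-methoxy-N,3-dimethyl-5-oxopentanamide
Conditions: Dess–Martin periodinane, NaHCO3, CH2Cl2, rt
Reagents that add atoms: none
Why: Dess–Martin oxidation of the primary alcohol gives the C(o) aldehyde.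

**Step 3**
Reactants: 3
Product: 4 (3R,5R)-5-hydroxy-N-methoxy-N,3-dimethylhept-6-enamide
Conditions: (CH2=CH)2Zn, (−)-MIB (10 mol%), toluene, 0 °C
Reagents that add atoms: divinylzinc, C=C[Zn]C=C
Why: Amino-isoborneol-catalysed enantioselective vinylzinc addition (Oppolzer–Walsh type); catalyst control overrides the weak 1,3-induction from C(m) and sets C(o) as (R). The vinyl group is a masked aldehyde at C(a).

**Step 4**
Reactants: 4
Product: 5 the 5-O-TBS ether of 4
Conditions: TBSOTf, 2,6-lutidine, CH2Cl2, −78 → 0 °C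
Reagents that add atoms: TBSOTf, CC(C)(C)[Si](C)(C)OS(=O)(=O)C(F)(F)F
Why: Silylation protects C(o)–OH; no stereocentre is touched.

**Step 5**
Reactants: 5
Product: 6 (3R,5R)-5-(TBS-oxy)-N-methoxy-N,3-dimethyl-6-oxohexanamide
Conditions: O3, CH2Cl2, −78 °C; then PPh3
Reagents that add atoms: ozone, [O-][O+]=O
Why: Ozonolysis converts the vinyl group into the α-silyloxy aldehyde at C(a), which is used at once to avoid epimerisation at C(o).

**Step 6**
Reactants: 6
Product: 7 anti-homoallylic alcohol (C(a)–OH, C(b)–Me, vinyl)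
Conditions: B-(E)-crotyldiisopinocampheylborane (enantiomer giving 7S at C(b)), THF, −78 °C; then NaOH, H2O2
Reagents that add atoms: (E)-crotyl-B(Ipc)2, C/C=C/CB(C1C(C)C2CC1C2(C)C)C1C(C)C2CC1C2(C)C
Why: Brown crotylboration through a chair transition state gives the anti adduct; reagent control sets C(b) as (S), and the C(a) carbinol is oxidised away in step 19.

**Step 7**
Reactants: 7
Product: 8 the 6-O-TES ether of 7
Conditions: TESCl, imidazole, DMF, rt
Reagents that add atoms: TESCl, CC[Si](Cl)(CC)CC
Why: A TES group on C(a)–OH can later be removed in the presence of the TBS on C(o).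

**Step 8**
Reactants: 8
Product: 9 α-hydroxy Weinreb amide (2R,3R,5R,6S,7S)
Conditions: KHMDS, THF, −78 °C; then (camphorsulfonyl)oxaziridine
Reagents that add atoms: (camphorsulfonyl)oxaziridine, CC1(C)C2CCC13CS(=O)(=O)N4OC34C2
Why: Davis α-hydroxylation of the amide enolate; approach anti to the β-methyl (Felkin-type) with chiral-oxaziridine control sets C(l) as (R), giving the ring-cis (acyclic anti) l/m relationship.

**Step 9**
Reactants: 9; 10 (E)-3-methylpent-2-enoic acid
Product: 11 ester of 9 with 10
Conditions: 2,4,6-Cl3C6H2COCl, Et3N, THF; then 9, DMAP, toluene, rt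
Reagents that add atoms: none (acid 10 is the listed reactant)
Why: Yamaguchi esterification at the only free hydroxyl installs the side-chain ester with the E-alkene retained.

**Step 10**
Reactants: 11
Product: 12 α-acyloxy ynone
Conditions: CH3C≡CMgBr, THF, −40 °C; cold NH4Cl quench
Reagents that add atoms: propynylmagnesium bromide, CC#C[Mg]Br
Why: Weinreb ketone synthesis stops cleanly at the ynone via the chelated tetrahedral intermediate, and the hindered enoate ester is untouched.

**Step 11**
Reactants: 13 3-(TBS-oxy)propanal; 14 3-methylbuta-1,2-diene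
Product: 15 (S)-1-(TBS-oxy)-4,4-dimethylhex-5-en-3-ol
Conditions: [Ir(cod)Cl]2, chiral bisphosphine, i-PrOH (H source), Cs2CO3, THF, 90 °C
Reagents that add atoms: none (14 is the listed reactant)
Why: Ir-catalysed reductive carbonyl tert-prenylation (Krische type) adds at the γ-carbon, forming the quaternary C(e) gem-dimethyl and the (S) carbinol C(f) in one step.

**Step 12**
Reactants: 15
Product: 16 (S)-4,4-dimethylhex-5-ene-1,3-diol
Conditions: TBAF, THF, 0 °C
Reagents that add atoms: none
Why: Fluoride removes the TBS group.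

**Step 13**
Reactants: 16
Product: 17 (S)-1-iodo-4,4-dimethylhex-5-en-3-ol
Conditions: I2, PPh3, imidazole, CH2Cl2/Et2O, 0 °C
Reagents that add atoms: iodine, II
Why: Appel-type iodination is selective for the unhindered primary alcohol over the neopentylic secondary one.

**Step 14**
Reactants: 12; 17
Product: 18 E-β-alkoxy enone (enol ether of C(i) with O on C(f))
Conditions: DABCO (20 mol%), CH2Cl2, 0 °C
Reagents that add atoms: none
Why: Amine-catalysed oxa-Michael addition of the hindered alcohol to the ynone gives the thermodynamic E-β-alkoxy enone through reversible addition–elimination; C(f) is untouched.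

**Step 15**
Reactants: 18
Product: 19 14-membered iodo enol-ether macrocycle (E-C(c)=C(d))
Conditions: Hoveyda–Grubbs II (10 mol%), toluene, 1 mM, 80 °C
Reagents that add atoms: none
Why: Ring-closing metathesis joins the two terminal vinyl groups (ethylene lost) and should favour the E-alkene in a ring of this size.

**Step 16**
Reactants: 19
Product: 20 THF-bridged macrocycle (C(j) is CH2)
Conditions: (TMS)3SiH (syringe pump), AIBN, PhH, 2 mM, 80 °C
Reagents that add atoms: none (silane delivers H only)
Why: Proposed new method: silyl-radical iodine abstraction gives a primary radical that adds 5-exo to the β-carbon (bearing O and Me) of the push–pull enone; the closest known reaction is the 5-exo radical cyclisation of β-alkoxyacrylates to 2,5-cis THFs, here applied to a fully substituted β-carbon inside a macrocycle. The macrocyclic chain forces C(e) and C(j) cis on the new THF, fixing the quaternary C(i)–O centre as (R), and the α-keto radical is quenched by H-transfer.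

**Step 17**
Reactants: 20
Product: 21 α-hydroxy ketone with C(j) as (S)
Conditions: KHMDS (1.05 equiv), THF, −78 °C; then (camphorsulfonyl)oxaziridine
Reagents that add atoms: (camphorsulfonyl)oxaziridine, CC1(C)C2CCC13CS(=O)(=O)N4OC34C2
Why: Kinetic enolisation at the unhindered CH2 (C(j)) rather than the tertiary C(l)–H, then Davis hydroxylation from the convex face, sets C(j) as (S).

**Step 18**
Reactants: 21
Product: 22 the C(a) free alcohol
Conditions: PPTS, MeOH, 0 °C
Reagents that add atoms: none
Why: Acid-labile TES is cleaved selectively in the presence of the TBS ether.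

**Step 19**
Reactants: 22
Product: 23 C(a) ketone (O-TBS still on C(o))
Conditions: Dess–Martin periodinane, NaHCO3, CH2Cl2, 0 °C
Reagents that add atoms: none
Why: Buffered Dess–Martin oxidation selectively oxidises the less hindered C(a) carbinol (the C(j) alcohol is neopentylic and α to a ketone) without epimerising C(b).

**Step 20**
Reactants: 23
Product: 24 tonantzitlolone A
Conditions: HF·pyridine, pyridine, THF, 0 °C → rt
Reagents that add atoms: none
Why: Fluoride removes the TBS group; the freed C(o)–OH adds to the C(k) ketone to give the THP hemiketal with the anomeric OH axial, fixing C(k) thermodynamically.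

## Compound list
1 | (R)-4-methyltetrahydropyran-2-one | C[C@@H]1CCOC(=O)C1 | starting material
2 | (R)-5-hydroxy-N-methoxy-N,3-dimethylpentanamide | CON(C)C(=O)C[C@H](C)CCO | intermediate
3 | (R)-N-methoxy-N,3-dimethyl-5-oxopentanamide | CON(C)C(=O)C[C@H](C)CC=O | intermediate
4 | (3R,5R)-5-hydroxy-N-methoxy-N,3-dimethylhept-6-enamide | CON(C)C(=O)C[C@H](C)C[C@@H](O)C=C | intermediate
5 | 5-O-TBS ether of 4 | CON(C)C(=O)C[C@H](C)C[C@@H](O[Si](C)(C)C(C)(C)C)C=C | intermediate
6 | (3R,5R)-5-(TBS-oxy)-N-methoxy-N,3-dimethyl-6-oxohexanamide | CON(C)C(=O)C[C@H](C)C[C@@H](O[Si](C)(C)C(C)(C)C)C=O | intermediate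
7 | (3R,5R,6S,7S)-5-(TBS-oxy)-6-hydroxy-N-methoxy-N,3,7-trimethylnon-8-enamide | CON(C)C(=O)C[C@H](C)C[C@@H](O[Si](C)(C)C(C)(C)C)[C@@H](O)[C@@H](C)C=C | intermediate
8 | 6-O-TES ether of 7 | CON(C)C(=O)C[C@H](C)C[C@@H](O[Si](C)(C)C(C)(C)C)[C@@H](O[Si](CC)(CC)CC)[C@@H](C)C=C | intermediate
9 | (2R,3R,5R,6S,7S)-2-hydroxy derivative of 8 | CON(C)C(=O)[C@H](O)[C@H](C)C[C@@H](O[Si](C)(C)C(C)(C)C)[C@@H](O[Si](CC)(CC)CC)[C@@H](C)C=C | intermediate
10 | (E)-3-methylpent-2-enoic acid | CC/C(C)=C/C(=O)O | starting material
11 | (E)-3-methylpent-2-enoate ester of 9 | CON(C)C(=O)[C@H](OC(=O)/C=C(/CC)C)[C@H](C)C[C@@H](O[Si](C)(C)C(C)(C)C)[C@@H](O[Si](CC)(CC)CC)[C@@H](C)C=C | intermediate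
12 | α-acyloxy ynone (Me–C≡C–C(=O)–CH(OCOR)–CH(Me)–CH2–CH(OTBS)–CH(OTES)–CH(Me)–CH=CH2) | CC#CC(=O)[C@H](OC(=O)/C=C(/CC)C)[C@H](C)C[C@@H](O[Si](C)(C)C(C)(C)C)[C@@H](O[Si](CC)(CC)CC)[C@@H](C)C=C | intermediate
13 | 3-(TBS-oxy)propanal | O=CCCO[Si](C)(C)C(C)(C)C | starting material
14 | 3-methylbuta-1,2-diene | CC(C)=C=C | starting material
15 | (S)-1-(TBS-oxy)-4,4-dimethylhex-5-en-3-ol | C=CC(C)(C)[C@@H](O)CCO[Si](C)(C)C(C)(C)C | intermediate
16 | (S)-4,4-dimethylhex-5-ene-1,3-diol | C=CC(C)(C)[C@@H](O)CCO | intermediate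
17 | (S)-1-iodo-4,4-dimethylhex-5-en-3-ol | C=CC(C)(C)[C@@H](O)CCI | intermediate
18 | E-β-alkoxy enone from 12 + 17 | C=CC(C)(C)[C@H](CCI)O/C(C)=C/C(=O)[C@H](OC(=O)/C=C(/CC)C)[C@H](C)C[C@@H](O[Si](C)(C)C(C)(C)C)[C@@H](O[Si](CC)(CC)CC)[C@@H](C)C=C | intermediate
19 | 14-membered iodo enol-ether macrocycle | ICC[C@@H]1O/C(C)=C/C(=O)[C@H](OC(=O)/C=C(/CC)C)[C@H](C)C[C@@H](O[Si](C)(C)C(C)(C)C)[C@@H](O[Si](CC)(CC)CC)[C@@H](C)/C=C/C1(C)C | intermediate
20 | THF-bridged macrocyclic ketone (C(j) = CH2) | C1C[C@@H]2O[C@@]1(C)CC(=O)[C@H](OC(=O)/C=C(/CC)C)[C@H](C)C[C@@H](O[Si](C)(C)C(C)(C)C)[C@@H](O[Si](CC)(CC)CC)[C@@H](C)/C=C/C2(C)C | intermediate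
21 | α-hydroxy ketone from 20 | C1C[C@@H]2O[C@@]1(C)[C@H](O)C(=O)[C@H](OC(=O)/C=C(/CC)C)[C@H](C)C[C@@H](O[Si](C)(C)C(C)(C)C)[C@@H](O[Si](CC)(CC)CC)[C@@H](C)/C=C/C2(C)C | intermediate
22 | C(a)-alcohol (TES removed) | C1C[C@@H]2O[C@@]1(C)[C@H](O)C(=O)[C@H](OC(=O)/C=C(/CC)C)[C@H](C)C[C@@H](O[Si](C)(C)C(C)(C)C)[C@@H](O)[C@@H](C)/C=C/C2(C)C | intermediate
23 | C(a)-ketone, O-TBS on C(o) | C1C[C@@H]2O[C@@]1(C)[C@H](O)C(=O)[C@H](OC(=O)/C=C(/CC)C)[C@H](C)C[C@@H](O[Si](C)(C)C(C)(C)C)C(=O)[C@@H](C)/C=C/C2(C)C | intermediate
24 | tonantzitlolone A | CC/C(C)=C/C(=O)O[C@@H]1[C@H](C)C[C@H]2O[C@]1(O)[C@@H](O)[C@@]1(C)CC[C@H](O1)C(C)(C)/C=C/[C@H](C)C2=O | target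

## Totals
Total steps: 20. Longest linear sequence: 17 (steps 1–10, then 14–20).

## Three steps most likely to fail
1. **Step 16 (radical cyclisation onto a fully substituted enone carbon in the macrocycle).** Simple reduction, or 5-exo attack on the neopentylic C(c)=C(d) alkene, may win.
   Fallback: form the THF polarly. Make the macrocyclic enone with the C(f) alcohol free (for example by HWE or RCM), epoxidise it nucleophilically, and open the α,β-epoxy ketone with the C(f)–OH under acid. That gives the THF and the C(j)–OH in one step.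
2. **Step 15 (RCM, reactivity and E-selectivity).** The gem-dimethyl allylic alkene is hindered, and a Z-isomer or oligomers may form.
   Fallback: change the closure to an intramolecular Julia–Kocienski olefination, with the PT-sulfone on the neopentyl carbon C(d) and an aldehyde at C(c). This gives the E-alkene and avoids carrying terminal vinyl groups through the radical step.
3. **Step 17 (regio- and stereoselective hydroxylation at C(j)).** Enolisation at C(l) or the wrong face at C(j) would give the wrong product.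
   Fallback: install the C(j) oxygen before cyclisation. Make a 2-benzyloxy-1,3-diketone in place of the ynone, form the vinylogous ester by Mitsunobu O-alkylation of the C(f) alcohol (using the enantiomeric alcohol to allow for inversion), and let the radical cyclisation of 19 terminate by H-transfer to a captodative radical.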